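**Remark:** ring atoms are numbered C1 (olefinic, bears the CH2O carbon C7), C2 (olefinic CH) and C3–C6 (carbinol carbons). Iodide 1 is taken as a catalogue compound (otherwise one step from methyl 2,3-O-isopropylidene-β-D-ribofuranoside with I2, PPh3, imidazole). Transient species of a single mechanistic event (organozinc, enamine) are not numbered.

## Retrosynthetic overview

1. The O7 benzoate goes on last, by selective primary acylation of tetraol 8; the O5 benzoate is put on when O5–H is the only free hydroxyl.
2. The cyclohexene C1–C6 (the only skeletal ring besides the two phenyls, which arrive with benzoyl chloride) is closed at C1=C2 by ring-closing carbonyl–olefin metathesis of keto-olefin 5.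
3. Keto-olefin 5 comes from one aldol bond, C5–C6: 2,2-dimethyl-1,3-dioxan-5-one (C7–C1–C6) plus the D-ribose-derived aldehyde 2 (C5–C4–C3–C2=CH2). (S)-Proline sets C5 and C6; ribose supplies C3 and C4.
4. Enabling feature: C1 is the central carbon of the 1,3-dioxygenated unit O7–C7–C1–C6–O6 (a masked dihydroxyacetone carbonyl), and its partner C2 is an unsubstituted CH next to the cis-diol C3/C4. C1=C2 can therefore be drawn as C=O plus C=CH2.
5. Ring order: dioxolane acetonide (present in 1) and dioxane acetonide (from 3) are temporary; the cyclohexene forms in step 4; both acetonides are removed in step 5.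

Key step: step 4

## Route

Step 1
Reactants: 1 methyl 5-deoxy-5-iodo-2,3-O-isopropylidene-β-D-ribofuranoside
Product: 2 (4R,5R)-2,2-dimethyl-5-vinyl-1,3-dioxolane-4-carbaldehyde (4,5-dideoxy-2,3-O-isopropylidene-D-erythro-pent-4-enose)
Conditions: Zn dust (activated, 10 equiv), THF/H2O 4:1, ultrasound, 40 °C; extractive work-up, used crude
Reagents that add atoms: none
Why: Bernet–Vasella reductive fragmentation: zinc inserts into the C–I bond and the organozinc expels the ring oxygen, which opens the furanoside to the aldehyde and the vinyl group and leaves the two acetonide-bearing stereocentres (later C4 and C3) untouched.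

Step 2
Reactants: 2 (4R,5R)-2,2-dimethyl-5-vinyl-1,3-dioxolane-4-carbaldehyde; 3 2,2-dimethyl-1,3-dioxan-5-one
Product: 4 (4S)-4-{(S)-hydroxy[(4S,5R)-2,2-dimethyl-5-vinyl-1,3-dioxolan-4-yl]methyl}-2,2-dimethyl-1,3-dioxan-5-one
Conditions: (S)-proline (0.3 equiv), DMF, 2 °C
Reagents that add atoms: none
Why: Proline-catalysed direct aldol reaction (enamine catalysis): the ring-locked (E)-enamine of 3 should add to one aldehyde face under catalyst control to give the anti aldol with (S) at both new centres (later C6 and C5), the pairing known to turn (R)-α-alkoxy aldehydes into D-tagatose-type (3S,4S,5R) arrays.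

Step 3
Reactants: 4 the aldol adduct
Product: 5 (S)-[(4S)-2,2-dimethyl-5-oxo-1,3-dioxan-4-yl][(4R,5R)-2,2-dimethyl-5-vinyl-1,3-dioxolan-4-yl]methyl benzoate
Conditions: BzCl (1.3 equiv), pyridine (3 equiv), CH2Cl2, −10 to 0 °C
Reagents that add atoms: benzoyl chloride, O=C(Cl)c1ccccc1
Why: Nucleophilic acyl substitution at the only free hydroxyl (O5) installs the C5 benzoate of the target regiospecifically and removes the acidic OH before the alkylidene step; the weak base and low temperature should keep the β-acyloxy ketone from eliminating or epimerising at C6.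

Step 4
Reactants: 5 the keto-olefin benzoate
Product: 7 tricyclic bis-acetonide benzoate (5-O-benzoyl-3,4:6,7-di-O-isopropylidene derivative of (3R,4R,5R,6R)-1-(hydroxymethyl)cyclohex-1-ene-3,4,5,6-tetrol), via molybdenum alkylidene 6 (not isolated)
Conditions: Mo(=CHCMe2Ph)(=N-2,6-iPr2C6H3)[OCMe(CF3)2]2 (1.1 equiv), benzene (0.01 M), 20 °C, argon
Reagents that add atoms: none
Why: The neophylidene complex first undergoes olefin metathesis with the terminal vinyl group of 5 (cycloaddition and cycloreversion through a molybdacyclobutane), releasing 3-methyl-3-phenylbut-1-ene and giving the substrate-bound alkylidene 6, whose carbene carbon C2 then adds across the ketone C1=O through an oxamolybdacyclobutane that collapses irreversibly to the C1=C2 bond and a molybdenum oxo complex. The closest known reaction type is the stoichiometric alkylidene-mediated ring-closing carbonyl–olefin metathesis of olefinic ketones to five-, six- and seven-membered cycloalkenes. The cyclohexene ring C1–C6 is closed by formation of the C1=C2 bond, a 6-exo attack of the C2 carbene carbon on the carbonyl carbon C1, which at the same time turns the dioxanone into the fused 4H-1,3-dioxine. No stereocentre is formed: C3–C6 are carried through unchanged, and C6, epimerisable while next to the ketone, is fixed once C1 becomes sp2. The step needs chemoselectivity (vinyl before carbonyl, ketone before benzoate, intramolecular before intermolecular): the monosubstituted olefin is the site the bulky neophylidene engages fastest, the α,α'-dialkoxy ketone is far more electrophilic than the ester carbonyl and sits at six-ring distance from the carbene, and high dilution suppresses dimerisation.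

Step 5
Reactants: 7 the tricyclic bis-acetonide benzoate
Product: 8 (1R,2R,5R,6R)-2,5,6-trihydroxy-3-(hydroxymethyl)cyclohex-3-en-1-yl benzoate
Conditions: CF3CO2H/H2O 9:1, 0 to 20 °C
Reagents that add atoms: none
Why: Acid-catalysed acetal hydrolysis (through the oxocarbenium ions at the two acetal carbons) frees O3, O4, O6 and O7, while the benzoate on O5 is stable to aqueous acid and should not migrate readily at low pH.

Step 6
Reactants: 8 the tetraol monobenzoate
Product: 9 [(3R,4R,5R,6R)-5-(benzoyloxy)-3,4,6-trihydroxycyclohex-1-en-1-yl]methyl benzoate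
Conditions: BzCl (1.05 equiv), 2,4,6-collidine (3 equiv), CH2Cl2/MeCN 1:1, −40 °C
Reagents that add atoms: benzoyl chloride, O=C(Cl)c1ccccc1
Why: Kinetically controlled acylation of the primary allylic hydroxyl O7–H, the least hindered of the four, with one equivalent of acid chloride and a hindered base at low temperature; the three secondary hydroxyls should react more slowly and base-promoted acyl migration should be negligible.

## Compound list

1 | methyl 5-deoxy-5-iodo-2,3-O-isopropylidene-β-D-ribofuranoside | CO[C@@H]1O[C@H](CI)[C@H]2OC(C)(C)O[C@@H]12 | starting material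
2 | (4R,5R)-2,2-dimethyl-5-vinyl-1,3-dioxolane-4-carbaldehyde | O=C[C@@H]1OC(C)(C)O[C@@H]1C=C | intermediate
3 | 2,2-dimethyl-1,3-dioxan-5-one | O=C1COC(C)(C)OC1 | starting material
4 | (4S)-4-{(S)-hydroxy[(4S,5R)-2,2-dimethyl-5-vinyl-1,3-dioxolan-4-yl]methyl}-2,2-dimethyl-1,3-dioxan-5-one | O=C1COC(C)(C)O[C@H]1[C@@H](O)[C@@H]2OC(C)(C)O[C@@H]2C=C | intermediate
5 | (S)-[(4S)-2,2-dimethyl-5-oxo-1,3-dioxan-4-yl][(4R,5R)-2,2-dimethyl-5-vinyl-1,3-dioxolan-4-yl]methyl benzoate | O=C1COC(C)(C)O[C@H]1[C@@H](OC(=O)c3ccccc3)[C@@H]2OC(C)(C)O[C@@H]2C=C | intermediate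
6 | molybdenum alkylidene of 5 (terminal CH2 replaced by the Mo(=N-2,6-iPr2C6H3)[OCMe(CF3)2]2 fragment) | O=C1COC(C)(C)O[C@H]1[C@@H](OC(=O)c3ccccc3)[C@@H]2OC(C)(C)O[C@@H]2C=[Mo](=Nc4c(C(C)C)cccc4C(C)C)(OC(C)(C(F)(F)F)C(F)(F)F)OC(C)(C(F)(F)F)C(F)(F)F | intermediate
7 | 5-O-benzoyl-3,4:6,7-di-O-isopropylidene derivative of (3R,4R,5R,6R)-1-(hydroxymethyl)cyclohex-1-ene-3,4,5,6-tetrol | O1CC2=C[C@H]3OC(C)(C)O[C@H]3[C@H](OC(=O)c4ccccc4)[C@@H]2OC1(C)C | intermediate
8 | (1R,2R,5R,6R)-2,5,6-trihydroxy-3-(hydroxymethyl)cyclohex-3-en-1-yl benzoate | OCC1=C[C@@H](O)[C@@H](O)[C@H](OC(=O)c2ccccc2)[C@@H]1O | intermediate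
9 | [(3R,4R,5R,6R)-5-(benzoyloxy)-3,4,6-trihydroxycyclohex-1-en-1-yl]methyl benzoate | O=C(OCC1=C[C@@H](O)[C@@H](O)[C@H](OC(=O)c2ccccc2)[C@@H]1O)c1ccccc1 | target

## Step count and risks

Total step count: 6. Longest linear sequence: 6 steps (1 to 9); compound 3 enters in step 2.

Steps most likely to fail:

**Step 4.** The alkylidene may be diverted before ring closure: intermolecular metathesis through the vinyl group, decomposition before the hindered ketone is olefinated, or attack on the benzoate carbonyl. The fallback is a two-stage olefin route that sets out from 5. Methylenation of the ketone with the Tebbe reagent Cp2Ti(μ-Cl)(μ-CH2)AlMe2 (THF, −40 to 0 °C; ketone before ester) should give the diene (R)-[(4R)-2,2-dimethyl-5-methylidene-1,3-dioxan-4-yl][(4R,5R)-2,2-dimethyl-5-vinyl-1,3-dioxolan-4-yl]methyl benzoate F1. Ring-closing olefin metathesis of F1 with the second-generation Grubbs catalyst RuCl2(=CHPh)(H2IMes)(PCy3) (CH2Cl2, 40 °C) closes C1=C2 with loss of ethene and comes back to the route at 7.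

**Step 2.** Stereocontrol may erode: the aldehyde can epimerise at its α-carbon through its own enamine during the slow reaction, and the catalyst-controlled face is anti-Felkin with respect to the α-alkoxy centre, so facial selectivity may be poor. The fallback is an auxiliary-controlled aldol at low temperature that sets out from 3. Condensation with (S)-1-amino-2-(methoxymethyl)pyrrolidine gives the hydrazone (S)-N-(2,2-dimethyl-1,3-dioxan-5-ylidene)-2-(methoxymethyl)pyrrolidin-1-amine F2. Deprotonation with t-BuLi (THF, −78 °C) and addition of 2 at −100 °C should give the aldol hydrazone of 4, F3. Cleavage with saturated aqueous oxalic acid in ether comes back to the route at 4.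

**Step 6.** Site selectivity may be lost: acylation of a secondary hydroxyl, double acylation, or base-promoted migration of the O5 benzoate. The fallback unmasks the hydroxyls in stages and sets out from 7. Selective hydrolysis of the more labile six-membered allylic 6,7-acetonide (60% aqueous AcOH, 20 °C) gives the 3,4-O-isopropylidene acetal of 8, F4. Benzoylation of its primary hydroxyl (BzCl, 2,4,6-collidine, CH2Cl2, −40 °C; the only competitor is the hindered O6–H) gives the 3,4-O-isopropylidene acetal of 9, F5. Aqueous CF3CO2H then removes the remaining acetonide and comes back to the route at 9.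

## Further compounds

F1 | step 4 | (R)-[(4R)-2,2-dimethyl-5-methylidene-1,3-dioxan-4-yl][(4R,5R)-2,2-dimethyl-5-vinyl-1,3-dioxolan-4-yl]methyl benzoate | C=C1COC(C)(C)O[C@H]1[C@@H](OC(=O)c3ccccc3)[C@@H]2OC(C)(C)O[C@@H]2C=C
F2 | step 2 | (S)-N-(2,2-dimethyl-1,3-dioxan-5-ylidene)-2-(methoxymethyl)pyrrolidin-1-amine | COC[C@@H]1CCCN1N=C1COC(C)(C)OC1
F3 | step 2 | (S)-2-(methoxymethyl)pyrrolidin-1-yl hydrazone of 4 | COC[C@@H]1CCCN1N=C1COC(C)(C)O[C@H]1[C@@H](O)[C@@H]2OC(C)(C)O[C@@H]2C=C
F4 | step 6 | 3,4-O-isopropylidene acetal of 8 (O6–H and O7–H free, O5 benzoate) | OCC1=C[C@H]2OC(C)(C)O[C@H]2[C@H](OC(=O)c3ccccc3)[C@@H]1O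
F5 | step 6 | 3,4-O-isopropylidene acetal of 9 | O=C(OCC1=C[C@H]2OC(C)(C)O[C@H]2[C@H](OC(=O)c3ccccc3)[C@@H]1O)c1ccccc1
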